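## Analysis of the target

The target (23, C29H26O4) is a 19-membered macrocyclic bis(bibenzyl). Four benzene rings form a loop through two diaryl ether oxygens (ring A–O–ring B and ring C–O–ring D) and two ethano bridges (ring B–CH2CH2–ring C and ring D–CH2CH2–ring A). Ring A is 1,3,4-trisubstituted: bridge carbon at C1, the ether oxygen to ring B at C3, a methoxy group at C4. Ring C has the same pattern, with the ether oxygen to ring D at C3 and a free hydroxyl at C4. Ring B is a para-phenylene and ring D a meta-phenylene. There is no stereocentre and no stereogenic double bond, so a stereocentre that appears on the way only has to disappear again. The sensitive site of the final compound is the electron-rich, catechol-type ring C with its free phenol; on the way, an aryl bromide and a silyl ether have to be carried.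

The synthesis is hard for three reasons. Rings A and C are near twins that differ only in OMe against OH. Both diaryl ethers sit on electron-rich rings without activation, so nucleophilic aromatic substitution is not available. A 19-membered ring has to be closed.

The strategy rests on ring C: its C1, which carries the bridge to ring B, lies para to the C4 oxygen. In the quinone monoketal of a 3-aryloxy-4-methoxyphenol this carbon is a ketone carbonyl and accepts a carbon nucleophile, and the ketal carbon comes back as C4–OH.

## Retrosynthetic reasoning

Target 23 from 22. The last operation only frees the ring C hydroxyl. Compound 22 is the macrocycle with that oxygen as a benzyl ether, and hydrogenolysis leaves the methyl ether, both diaryl ethers and the bridges alone.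

Macrocycle 22 from 21. The bond cut is ring A C3–O, the ether to ring B. Both ends are cheap to carry: the bromine on ring A arrives with 6 and the ring B oxygen arrives with 13. Cutting here keeps both bridges for intermolecular C–C bond formation. It also keeps the hindered, doubly ortho-oxygenated ring C out of the ring closure, which would be the case for a cut at ring C–O–ring D. The forward reaction is a copper-catalysed intramolecular O-arylation of a para-alkyl phenol by an ortho-methoxy aryl bromide under high dilution.

Phenol 21 from 19 by way of 20. In 19 the ring C hydroxyl is free and would compete for the ring A bromide, leading to a 12-membered ether. It is therefore benzylated (20) before the ring B silyl ether is removed (21). The silyl group is triisopropylsilyl and not the smaller tert-butyldimethylsilyl, because it has to outlast carbonate and phenoxide during the benzylation without cleavage or transfer to the ring C oxygen.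

Phenol 19 from 17 by way of 18. Ring C is traced back to a cyclohexadiene. The ketal carbon of 17 becomes the C4–OH carbon and the carbinol carbon becomes C1. Forward, aqueous acid turns the ketal into the dienone 18, and a two-electron reduction expels the tertiary hydroxyl. The gain is that the ring C oxygen appears as a free phenol while the ring A oxygen has been a methyl ether since 6, so the two rings are told apart by oxidation level and not by protection.

Adduct 17 from 12 and 16. This is the central cut: the bond between the bridge CH2 and ring C C1. A normal polarity would need ring C as nucleophile at a carbon para to oxygen, which means Friedel–Crafts chemistry with poor regiocontrol on a ring with two oxygen substituents. In 12 the same carbon is a carbonyl, and the two-carbon arm of ring B comes as the carbanion 16. The forward reaction has to give 1,2-addition in the presence of two enone double bonds and an aryl bromide.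

Grignard reagent 16 from 15, 14 and 13. The arylethyl bromide 15 comes from 13 by turning the primary alcohol into the bromide (14) and silylating the phenol. The order matters, because the bromide can be made in strong acid only while the phenol is free.

Monoketal 12 from 11. The cut is at the second methoxy group on the ketal carbon. A para-methoxyphenol is oxidised in an alcohol solvent by a trivalent iodine reagent, and the solvent adds at the carbon that already bears OMe. The phenol 11 thus holds ring C one oxidation step below the electrophile.

Phenol 11 from 10, and 10 from 5 and 9. The ring D–ring A bridge is cut at its central C–C bond and made as an alkene, from the ring D aldehyde 5 and the ring A ylide 9. The ylide comes from the phosphonium salt 8, which comes from 6 through the alcohol 7. The alkene is then saturated without touching the bromine. Building the bridge from two benzylic carbons uses the aldehyde groups that the commercial rings already carry.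

Aldehyde 5 from 3 by way of 4, and 3 from 1 and 2. The ring C–O–ring D ether is cut at the ring D carbon and made by an intermolecular copper-catalysed coupling of the phenol of 1 with the bromide 2. The formyl group of 1 is then replaced by hydroxyl through oxygen insertion and loss of formate (4). The acetal in 2 keeps the ring D aldehyde out of that oxidation and is removed in the same step.

## Alternatives that were turned down

Alternative 1: The disconnection is the central C–C bond of the ring D–ring A bridge, traced back to a CH2–SO2–CH2 unit in the 20-membered macrocyclic sulfone A2. Forward, A2 is halogenated at an α-carbon and treated with base; the episulfone loses SO2 and gives the 19-membered stilbene A1 (Ramberg–Bäcklund reaction), which is hydrogenated with loss of the benzyl group. In its favour, the ring that is actually closed is a thioether or sulfone ring, made from a thiolate and a benzylic halide. This is a more dependable macrocyclisation than the copper-catalysed aryl ether closure of step 14, and on this point the alternative is stronger. The final hydrogenation would saturate the alkene and remove the benzyl group at once. Against it, both diaryl ethers have to be made beforehand by intermolecular couplings, and the ring A and ring C oxygens are still told apart only by protection. Two extra benzylic carbons must be functionalised, and sulfur has to be put in, oxidised and taken out. The halogenating base conditions are also a risk for electron-rich arenes. The chosen route puts its redox work into ring C, where it forms a bridge bond and sets the OH/OMe difference in the same two steps (10 and 11).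

Alternative 2: The disconnection is the ring C–O bond to ring D, with ring C held as a cyclohexanone. The seco compound A4, a 2-bromo-4-alkylcyclohexanone carrying a free ring D phenol, would close to the macrocyclic 2-aryloxycyclohexanone A3 by displacement of bromide, and A3 would be dehydrogenated to the phenol at the end. In its favour, the ether bond forms at an activated sp3 carbon under mild base and without a metal, which is easier than any arylation of a phenol. The ketone oxygen also becomes the free ring C hydroxyl without protection, so it equals the chosen route on that point. Against it, a macrocyclic SN2 reaction at a secondary α-bromoketone competes with elimination to the enone and with Favorskii rearrangement. Ring C would have to be built from a non-aromatic six-membered ring with its side chain, which costs steps. The last step would be a double dehydrogenation of an α-aryloxy ketone in a molecule with three electron-rich arenes and four benzylic CH2 groups. The chosen route reaches the aromatic level of ring C by a mild reduction (17 to 19) and not by a late oxidation, and it buys ring C as the aromatic compound 1.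

Alternative 3: The disconnection is the same ring A–O bond that step 14 makes, but by oxidative phenol coupling. The open bis-phenol A6, with a 2,6-dibromophenol as ring A and a 2,6-dichlorophenol as ring B, would be oxidised by Tl(NO3)3 (trivalent thallium). The ring B oxygen attacks a bromine-bearing ortho carbon of ring A, and reduction of the dienone with zinc gives the macrocyclic diaryl ether A5. In its favour, the ring closes at room temperature from two free phenols, with no aryl halide–copper chemistry at a hindered ortho-oxygenated carbon. As a way to form this particular bond it is at least as strong as step 14. Against it, four halogens have to be installed as control elements and removed again, the oxidant is a stoichiometric and highly toxic thallium salt, and ring A comes out as a free phenol that still needs methylation. The ring A/ring C distinction therefore again depends on protection (benzyl on ring C). The ring C–O–ring D ether and both bridges would also still have to be made conventionally. The chosen route closes the ring with catalytic copper from 21 and spends its key step on a bridge C–C bond and on the ring C oxygen pattern.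

Key step: step 10

Remark: the target has no stereogenic element; 2 is taken as purchased (it is the ethylene acetal of 3-bromobenzaldehyde and can be made from that aldehyde in one step if needed).

## Route

Step 1
Reactants: 1 isovanillin (3-hydroxy-4-methoxybenzaldehyde); 2 2-(3-bromophenyl)-1,3-dioxolane
Product: 3 3-[3-(1,3-dioxolan-2-yl)phenoxy]-4-methoxybenzaldehyde
Conditions: CuI (10 mol%), N,N-dimethylglycine·HCl (30 mol%), Cs2CO3, 1,4-dioxane, 100 °C
Reagents that add atoms: none
Why: Ligand-accelerated Ullmann diaryl ether coupling of a phenoxide with an unhindered aryl bromide; the non-enolisable aldehyde and the acetal are stable to carbonate, and only one aldehyde is free afterwards.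

Step 2
Reactants: 3 3-[3-(1,3-dioxolan-2-yl)phenoxy]-4-methoxybenzaldehyde
Product: 5 3-(5-hydroxy-2-methoxyphenoxy)benzaldehyde, via aryl formate 4 (not isolated)
Conditions: mCPBA, NaHCO3, CH2Cl2, 0 °C to rt; aq Na2S2O3 quench; then 2 M HCl, THF, rt
Reagents that add atoms: 3-chloroperoxybenzoic acid (mCPBA), OOC(=O)c1cccc(Cl)c1; water, O
Why: Baeyer–Villiger (Dakin-type) oxidation; the aryl group para to OMe migrates to give formate 4, while the ring D aldehyde is masked as the acetal and cannot be oxidised. Aqueous acid then cleaves the formate and the dioxolane together, after the excess peracid has been destroyed.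

Step 3
Reactants: 6 3-bromo-4-methoxybenzaldehyde
Product: 7 (3-bromo-4-methoxyphenyl)methanol
Conditions: NaBH4, MeOH, 0 °C
Reagents that add atoms: none
Why: Hydride reduction of an aromatic aldehyde; the aryl bromide is inert.

Step 4
Reactants: 7 (3-bromo-4-methoxyphenyl)methanol
Product: 8 (3-bromo-4-methoxybenzyl)triphenylphosphonium bromide
Conditions: PPh3·HBr, MeCN, reflux
Reagents that add atoms: triphenylphosphine hydrobromide, [Br-].[PH+](c1ccccc1)(c1ccccc1)c1ccccc1
Why: Direct conversion of a benzylic alcohol into the phosphonium salt; the para-methoxy group assists acid ionisation of the benzylic C–O bond and triphenylphosphine captures the electrophile.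

Step 5
Reactants: 5 3-(5-hydroxy-2-methoxyphenoxy)benzaldehyde; 8 (3-bromo-4-methoxybenzyl)triphenylphosphonium bromide
Product: 10 3-{3-[2-(3-bromo-4-methoxyphenyl)ethenyl]phenoxy}-4-methoxyphenol (E/Z mixture), via phosphonium ylide 9 (not isolated)
Conditions: KOtBu (2.3 equiv), THF, 0 °C to rt, N2
Reagents that add atoms: none
Why: Wittig olefination with a semi-stabilised benzylic ylide; the extra equivalent of base holds the phenol as its phenoxide, which sits on ring C and does not deactivate the ring D aldehyde. The alkene geometry is irrelevant because step 6 saturates it.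

Step 6
Reactants: 10 3-{3-[2-(3-bromo-4-methoxyphenyl)ethenyl]phenoxy}-4-methoxyphenol
Product: 11 3-{3-[2-(3-bromo-4-methoxyphenyl)ethyl]phenoxy}-4-methoxyphenol
Conditions: TsNHNH2 (excess, in portions), NaOAc, THF–H2O, reflux
Reagents that add atoms: none
Why: Diimide reduction, a concerted syn transfer of two hydrogens to the C=C bond; unlike hydrogenation over palladium it cannot cleave the aryl C–Br bond needed in step 14.

Step 7
Reactants: 11 3-{3-[2-(3-bromo-4-methoxyphenyl)ethyl]phenoxy}-4-methoxyphenol
Product: 12 3-{3-[2-(3-bromo-4-methoxyphenyl)ethyl]phenoxy}-4,4-dimethoxycyclohexa-2,5-dien-1-one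
Conditions: PhI(OAc)2, MeOH, 0 °C, short reaction time; NaHCO3 work-up
Reagents that add atoms: methanol, CO
Why: Oxidative dearomatisation of a para-methoxyphenol by a trivalent iodine reagent; methanol adds at the carbon para to the phenol oxygen, which already bears OMe, giving the quinone monoketal. Rings A and D have no free phenol and are not oxidised.

Step 8
Reactants: 13 4-hydroxyphenethyl alcohol (4-(2-hydroxyethyl)phenol)
Product: 14 4-(2-bromoethyl)phenol
Conditions: 48% aq HBr, 90 °C
Reagents that add atoms: hydrogen bromide, Br
Why: SN2 substitution of the protonated primary alcohol by bromide; the phenol does not react under these conditions.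

Step 9
Reactants: 14 4-(2-bromoethyl)phenol
Product: 15 [4-(2-bromoethyl)phenoxy]triisopropylsilane
Conditions: TIPSCl, imidazole, DMF, rt
Reagents that add atoms: chlorotriisopropylsilane (TIPSCl), CC(C)[Si](Cl)(C(C)C)C(C)C
Why: Imidazole-promoted O-silylation of a phenol; the base is too weak to cause elimination or phenoxide participation at the bromoethyl chain.

Step 10
Reactants: 15 [4-(2-bromoethyl)phenoxy]triisopropylsilane; 12 3-{3-[2-(3-bromo-4-methoxyphenyl)ethyl]phenoxy}-4,4-dimethoxycyclohexa-2,5-dien-1-one
Product: 17 3-{3-[2-(3-bromo-4-methoxyphenyl)ethyl]phenoxy}-4,4-dimethoxy-1-{2-[4-(triisopropylsilyloxy)phenyl]ethyl}cyclohexa-2,5-dien-1-ol (racemic), via Grignard reagent 16 (not isolated)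
Conditions: Mg turnings, THF, 40 °C (15 to 16, 1.5 equiv); then added to 12, THF, −78 to −40 °C; aq NH4Cl
Reagents that add atoms: none
Why: The alkylmagnesium bromide 16 attacks the dienone carbonyl of 12, the future C1 of ring C, in a polar 1,2-addition, and work-up gives the tertiary bis-allylic alcohol 17; this is the known 1,2-addition of Grignard reagents to para-quinone monoketals, related to the carbonyl addition to vinylogous esters in the Stork–Danheiser sequence. No ring is closed. The carbinol carbon is a new stereocentre formed without control, which does not matter because step 11 returns it to sp2. Carbonyl attack has to win over conjugate attack: the gem-dimethoxy carbon shields the β-carbon on one side, and on the other the C3 aryloxy group makes the double bond an electron-rich vinylogous ester. A hard, non-stabilised alkylmagnesium reagent at −78 °C follows this bias. The ring A bromide has to survive, and bromine–magnesium exchange between an electron-rich bromoanisole and a primary alkyl Grignard reagent does not occur at this temperature. The dienone has no α-hydrogen, so enolisation is impossible; the remaining competitor, reduction of the monoketal by hydride or electron transfer, is held down by the low temperature and by adding the reagent to the ketone.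

Step 11
Reactants: 17 3-{3-[2-(3-bromo-4-methoxyphenyl)ethyl]phenoxy}-4,4-dimethoxy-1-{2-[4-(triisopropylsilyloxy)phenyl]ethyl}cyclohexa-2,5-dien-1-ol
Product: 19 2-{3-[2-(3-bromo-4-methoxyphenyl)ethyl]phenoxy}-4-{2-[4-(triisopropylsilyloxy)phenyl]ethyl}phenol, via para-quinol 18 (not isolated)
Conditions: AcOH–THF–H2O (3:1:1), rt; then Zn dust, rt to 40 °C
Reagents that add atoms: water, O
Why: The ketal ionises to an oxocarbenium ion far faster than the tertiary alcohol does and is hydrolysed to para-quinol 18. Zinc then reduces the cross-conjugated dienone by two electrons with loss of the 4-hydroxyl, and the ring aromatises (reductive aromatisation of para-quinols), with the new alkyl group para to OH. The aryl bromide and the aryl silyl ether are stable to zinc in acetic acid at this temperature.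

Step 12
Reactants: 19 2-{3-[2-(3-bromo-4-methoxyphenyl)ethyl]phenoxy}-4-{2-[4-(triisopropylsilyloxy)phenyl]ethyl}phenol
Product: 20 {4-[2-(4-benzyloxy-3-{3-[2-(3-bromo-4-methoxyphenyl)ethyl]phenoxy}phenyl)ethyl]phenoxy}triisopropylsilane
Conditions: BnBr, K2CO3, acetone, 50 °C
Reagents that add atoms: benzyl bromide, BrCc1ccccc1
Why: Williamson etherification of the only free phenol; the bulky triisopropylsilyl ether resists carbonate and phenoxide, so the ring B oxygen stays masked.

Step 13
Reactants: 20 {4-[2-(4-benzyloxy-3-{3-[2-(3-bromo-4-methoxyphenyl)ethyl]phenoxy}phenyl)ethyl]phenoxy}triisopropylsilane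
Product: 21 4-[2-(4-benzyloxy-3-{3-[2-(3-bromo-4-methoxyphenyl)ethyl]phenoxy}phenyl)ethyl]phenol
Conditions: TBAF, THF, 0 °C
Reagents that add atoms: none
Why: Fluoride cleavage of an aryl silyl ether, driven by the Si–F bond; benzyl ether, methyl ether and aryl bromide are untouched.

Step 14
Reactants: 21 4-[2-(4-benzyloxy-3-{3-[2-(3-bromo-4-methoxyphenyl)ethyl]phenoxy}phenyl)ethyl]phenol
Product: 22 O-benzyl macrocycle (23 with the ring C hydroxyl as benzyl ether)
Conditions: CuI (30 mol%), N,N-dimethylglycine·HCl, Cs2CO3, 1,4-dioxane, 100 °C, 2 mM, slow addition
Reagents that add atoms: none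
Why: Intramolecular Ullmann diaryl ether coupling; the unhindered para-alkyl phenoxide of ring B is arylated by the ring A bromide through a monovalent copper phenoxide, and high dilution favours the 19-membered ring over oligomers. The ring C oxygen is benzylated and cannot compete.

Step 15
Reactants: 22 O-benzyl macrocycle
Product: 23 target macrocycle CNP0132125.0
Conditions: H2 (1 atm), Pd/C, EtOAc–EtOH, rt
Reagents that add atoms: none
Why: Hydrogenolysis of the benzylic C–O bond frees the ring C phenol; no halogen or alkene is left, and the diaryl ethers and the methyl ether are stable.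

## Compound list

1 | isovanillin (3-hydroxy-4-methoxybenzaldehyde) | COc1ccc(C=O)cc1O | starting material
2 | 2-(3-bromophenyl)-1,3-dioxolane | Brc1cccc(c1)C1OCCO1 | starting material
3 | 3-[3-(1,3-dioxolan-2-yl)phenoxy]-4-methoxybenzaldehyde | COc1ccc(C=O)cc1Oc1cccc(c1)C1OCCO1 | intermediate
4 | 3-[3-(1,3-dioxolan-2-yl)phenoxy]-4-methoxyphenyl formate (not isolated) | COc1ccc(OC=O)cc1Oc1cccc(c1)C1OCCO1 | intermediate
5 | 3-(5-hydroxy-2-methoxyphenoxy)benzaldehyde | COc1ccc(O)cc1Oc1cccc(C=O)c1 | intermediate
6 | 3-bromo-4-methoxybenzaldehyde | COc1ccc(C=O)cc1Br | starting material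
7 | (3-bromo-4-methoxyphenyl)methanol | COc1ccc(CO)cc1Br | intermediate
8 | (3-bromo-4-methoxybenzyl)triphenylphosphonium bromide | COc1ccc(C[P+](c2ccccc2)(c2ccccc2)c2ccccc2)cc1Br.[Br-] | intermediate
9 | (3-bromo-4-methoxybenzylidene)triphenylphosphorane (not isolated) | COc1ccc(C=P(c2ccccc2)(c2ccccc2)c2ccccc2)cc1Br | intermediate
10 | 3-{3-[2-(3-bromo-4-methoxyphenyl)ethenyl]phenoxy}-4-methoxyphenol (E/Z mixture) | COc1ccc(O)cc1Oc1cccc(C=Cc2ccc(OC)c(Br)c2)c1 | intermediate
11 | 3-{3-[2-(3-bromo-4-methoxyphenyl)ethyl]phenoxy}-4-methoxyphenol | COc1ccc(O)cc1Oc1cccc(CCc2ccc(OC)c(Br)c2)c1 | intermediate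
12 | 3-{3-[2-(3-bromo-4-methoxyphenyl)ethyl]phenoxy}-4,4-dimethoxycyclohexa-2,5-dien-1-one (fragment 2) | O=C1C=CC(OC)(OC)C(Oc2cccc(CCc3ccc(OC)c(Br)c3)c2)=C1 | intermediate
13 | 4-hydroxyphenethyl alcohol | OCCc1ccc(O)cc1 | starting material
14 | 4-(2-bromoethyl)phenol | BrCCc1ccc(O)cc1 | intermediate
15 | [4-(2-bromoethyl)phenoxy]triisopropylsilane | CC(C)[Si](C(C)C)(C(C)C)Oc1ccc(CCBr)cc1 | intermediate
16 | 2-[4-(triisopropylsilyloxy)phenyl]ethylmagnesium bromide (fragment 1, not isolated) | CC(C)[Si](C(C)C)(C(C)C)Oc1ccc(CC[Mg]Br)cc1 | intermediate
17 | 3-{3-[2-(3-bromo-4-methoxyphenyl)ethyl]phenoxy}-4,4-dimethoxy-1-{2-[4-(triisopropylsilyloxy)phenyl]ethyl}cyclohexa-2,5-dien-1-ol (racemic) | CC(C)[Si](C(C)C)(C(C)C)Oc1ccc(CCC2(O)C=CC(OC)(OC)C(Oc3cccc(CCc4ccc(OC)c(Br)c4)c3)=C2)cc1 | intermediate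
18 | 2-{3-[2-(3-bromo-4-methoxyphenyl)ethyl]phenoxy}-4-hydroxy-4-{2-[4-(triisopropylsilyloxy)phenyl]ethyl}cyclohexa-2,5-dien-1-one (racemic, not isolated) | CC(C)[Si](C(C)C)(C(C)C)Oc1ccc(CCC2(O)C=CC(=O)C(Oc3cccc(CCc4ccc(OC)c(Br)c4)c3)=C2)cc1 | intermediate
19 | 2-{3-[2-(3-bromo-4-methoxyphenyl)ethyl]phenoxy}-4-{2-[4-(triisopropylsilyloxy)phenyl]ethyl}phenol | CC(C)[Si](C(C)C)(C(C)C)Oc1ccc(CCc2ccc(O)c(Oc3cccc(CCc4ccc(OC)c(Br)c4)c3)c2)cc1 | intermediate
20 | {4-[2-(4-benzyloxy-3-{3-[2-(3-bromo-4-methoxyphenyl)ethyl]phenoxy}phenyl)ethyl]phenoxy}triisopropylsilane | CC(C)[Si](C(C)C)(C(C)C)Oc1ccc(CCc2ccc(OCc5ccccc5)c(Oc3cccc(CCc4ccc(OC)c(Br)c4)c3)c2)cc1 | intermediate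
21 | 4-[2-(4-benzyloxy-3-{3-[2-(3-bromo-4-methoxyphenyl)ethyl]phenoxy}phenyl)ethyl]phenol | Oc1ccc(CCc2ccc(OCc5ccccc5)c(Oc3cccc(CCc4ccc(OC)c(Br)c4)c3)c2)cc1 | intermediate
22 | O-benzyl macrocycle (ring C benzyl ether of the target) | COc1ccc2cc1Oc1ccc(cc1)CCc1ccc(OCc3ccccc3)c(c1)Oc1cccc(c1)CC2 | intermediate
23 | target macrocycle CNP0132125.0 | COc1ccc2cc1Oc1ccc(cc1)CCc1ccc(O)c(c1)Oc1cccc(c1)CC2 | target

## Step count and risk

Total: 15 steps. Longest linear sequence: 11 steps, from 1 to 23 (steps 1, 2, 5, 6, 7, 10, 11, 12, 13, 14, 15).

Step 10 (key step). The most likely failure is reduction of the monoketal in place of addition. A primary alkylmagnesium reagent has β-hydrogens and can also transfer an electron, and either path returns ring C to the phenol oxidation level. Homocoupling during formation of 16 also costs material. Fallback, setting out from 12 and rejoining at 19: the carbon nucleophile is changed to an acetylide, which has no β-hydrogen and is a poor electron donor. [(4-Ethynylphenoxy)]triisopropylsilane F1 (from 4-ethynylphenol by silylation) is lithiated with n-BuLi in THF at −78 °C and added to 12 to give the propargylic quinol ketal F2. Aqueous acetic acid gives the alkynyl para-quinol F3, which is not isolated, and zinc dust gives the diarylalkyne phenol F4. Exhaustive diimide reduction (TsNHNH2, NaOAc, reflux) saturates the triple bond without touching the bromide and gives 19.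

Step 14. Intermolecular coupling to oligomers and loss of bromine by protodehalogenation are the likely losses, because the bromide is ortho to a methoxy group on an electron-rich ring and oxidative addition is slow. Fallback, setting out from 21 and rejoining at 22: the ring A bromide is turned into a boron partner and the ether is closed oxidatively at room temperature. Miyaura borylation (bis(pinacolato)diboron, PdCl2(dppf), KOAc, dioxane, 90 °C) gives the pinacol boronate F5. NaIO4 and NH4OAc in aqueous acetone give the boronic acid F6. Intramolecular Chan–Lam coupling (Cu(OAc)2, Et3N, 4 Å molecular sieves, CH2Cl2, air, high dilution) gives 22.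

Step 11. Two processes can divert the aromatisation. Electron transfer before the ketal is hydrolysed would expel the hydroxyl from the O-methyl oxocarbenium ion and leave ring C as a methyl ether. Acid ionisation at the carbinol carbon, helped by the C3 aryloxy group, would lead to loss of the ring D phenol by a vinylogous transposition. The two-stage protocol, hydrolysis first and zinc second, is meant to prevent both. Fallback, setting out from 17 and rejoining at 19: hydrolysis under buffered conditions (pyridinium p-toluenesulfonate, aqueous acetone) and isolation of 18. A 1,2-reduction of the dienone under Luche conditions (NaBH4, CeCl3·7H2O, MeOH, −78 °C) then gives the cyclohexadiene-1,4-diol F7. A trace of acid makes F7 lose the tertiary hydroxyl and the proton at the carbinol carbon to give 19. The electron-transfer step is thus replaced by hydride addition and dehydration.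

Step 7. The monoketal is a vinylogous aryl ester, so prolonged contact with acidic methanol can exchange the ring D aryloxy group for methoxy by conjugate addition and elimination; over-oxidation is the second risk. Fallback, setting out from 11 and rejoining at 12: the phenol is methylated (MeI, K2CO3, acetone) to the 1,4-dimethoxyarene F8. Anodic oxidation (Pt anode, KOH, MeOH, 0 °C) gives the quinone bisketal F9. Dilute aqueous acetic acid in acetone hydrolyses the ketal remote from the aryloxy-bearing carbon, because only that ionisation is stabilised through the enol ether, and gives 12.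

## Further compounds

F1 | step 10 | [(4-ethynylphenoxy)]triisopropylsilane | CC(C)[Si](C(C)C)(C(C)C)Oc1ccc(C#C)cc1
F2 | step 10 | 3-{3-[2-(3-bromo-4-methoxyphenyl)ethyl]phenoxy}-4,4-dimethoxy-1-{[4-(triisopropylsilyloxy)phenyl]ethynyl}cyclohexa-2,5-dien-1-ol (racemic) | CC(C)[Si](C(C)C)(C(C)C)Oc1ccc(C#CC2(O)C=CC(OC)(OC)C(Oc3cccc(CCc4ccc(OC)c(Br)c4)c3)=C2)cc1
F3 | step 10 | 2-{3-[2-(3-bromo-4-methoxyphenyl)ethyl]phenoxy}-4-hydroxy-4-{[4-(triisopropylsilyloxy)phenyl]ethynyl}cyclohexa-2,5-dien-1-one (racemic, not isolated) | CC(C)[Si](C(C)C)(C(C)C)Oc1ccc(C#CC2(O)C=CC(=O)C(Oc3cccc(CCc4ccc(OC)c(Br)c4)c3)=C2)cc1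
F4 | step 10 | 2-{3-[2-(3-bromo-4-methoxyphenyl)ethyl]phenoxy}-4-{[4-(triisopropylsilyloxy)phenyl]ethynyl}phenol | CC(C)[Si](C(C)C)(C(C)C)Oc1ccc(C#Cc2ccc(O)c(Oc3cccc(CCc4ccc(OC)c(Br)c4)c3)c2)cc1
F5 | step 14 | 4-{2-[4-benzyloxy-3-(3-{2-[4-methoxy-3-(4,4,5,5-tetramethyl-1,3,2-dioxaborolan-2-yl)phenyl]ethyl}phenoxy)phenyl]ethyl}phenol | Oc1ccc(CCc2ccc(OCc3ccccc3)c(Oc3cccc(CCc4ccc(OC)c(B5OC(C)(C)C(C)(C)O5)c4)c3)c2)cc1
F6 | step 14 | {5-[2-(3-{2-benzyloxy-5-[2-(4-hydroxyphenyl)ethyl]phenoxy}phenyl)ethyl]-2-methoxyphenyl}boronic acid | Oc1ccc(CCc2ccc(OCc3ccccc3)c(Oc3cccc(CCc4ccc(OC)c(B(O)O)c4)c3)c2)cc1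
F7 | step 11 | 2-{3-[2-(3-bromo-4-methoxyphenyl)ethyl]phenoxy}-4-{2-[4-(triisopropylsilyloxy)phenyl]ethyl}cyclohexa-2,5-diene-1,4-diol (diastereomer mixture) | CC(C)[Si](C(C)C)(C(C)C)Oc1ccc(CCC2(O)C=CC(O)C(Oc3cccc(CCc4ccc(OC)c(Br)c4)c3)=C2)cc1
F8 | step 7 | 2-{3-[2-(3-bromo-4-methoxyphenyl)ethyl]phenoxy}-1,4-dimethoxybenzene | COc1ccc(OC)c(Oc2cccc(CCc3ccc(OC)c(Br)c3)c2)c1
F9 | step 7 | 1-{3-[2-(3-bromo-4-methoxyphenyl)ethyl]phenoxy}-3,3,6,6-tetramethoxycyclohexa-1,4-diene | COC1(OC)C=CC(OC)(OC)C(Oc2cccc(CCc3ccc(OC)c(Br)c3)c2)=C1
A1 | alternative 1 | macrocyclic stilbene with ring C benzyl ether (E shown) | COc1ccc(/C=C/c2cccc(c2)Oc2cc(ccc2OCc2ccccc2)CCc2ccc(cc2)O3)cc13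
A2 | alternative 1 | 20-membered macrocyclic dibenzyl sulfone with ring C benzyl ether | COc1ccc(CS(=O)(=O)Cc2cccc(c2)Oc2cc(ccc2OCc2ccccc2)CCc2ccc(cc2)O3)cc13
A3 | alternative 2 | macrocyclic 2-aryloxycyclohexanone (diastereomer mixture) | COc1ccc2cc1Oc1ccc(cc1)CCC1CCC(=O)C(C1)Oc1cccc(c1)CC2
A4 | alternative 2 | open 2-bromo-4-alkylcyclohexanone with free ring D phenol (diastereomer mixture) | COc1ccc(CCc2cccc(O)c2)cc1Oc1ccc(CCC2CCC(=O)C(Br)C2)cc1
A5 | alternative 3 | halogenated macrocyclic diaryl ether with free ring A phenol and ring C benzyl ether | Oc1c(Br)cc2cc1Oc1c(Cl)cc(cc1Cl)CCc1ccc(OCc3ccccc3)c(c1)Oc1cccc(c1)CC2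
A6 | alternative 3 | open bis-phenol with 2,6-dibromophenol ring A and 2,6-dichlorophenol ring B | Oc1c(Br)cc(CCc2cccc(Oc3cc(CCc4cc(Cl)c(O)c(Cl)c4)ccc3OCc3ccccc3)c2)cc1Br
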